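**Retrosynthetic overview**

- Feature: ring B holds an intact pentane-2,4-dione unit, C9–C8(=O)–C7–C11(=O)–C12. Its central carbon C7 is bonded to the C6 methine and its terminal carbon C9 to the C10 carbinol, and C6 and C10 both sit on quaternary C5 of ring A.
- Last disconnections: the C9 angelate (Yamaguchi esterification) and the C9 hydroxyl (Rubottom oxidation of the C8=C9 ring enol ether), leading back to the ring B ketol.
- Key disconnection: C6=C7 and C9–C10 are cut together ([3+3], Knoevenagel condensation then intramolecular aldol addition), giving acetylacetone and a ring A β-keto aldehyde. The aldehyde already carries the C3 acetate, because a C3 ketone could not be reduced selectively once the enedione exists.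
- Ring A is built first: copper-catalysed asymmetric conjugate methylation of a quinone monoketal (C4), two enolate alkylations (quaternary C5), then ketal hydrolysis and hindered-hydride reduction (C3). Ring B is closed second, in the key step.

Key step: step 10

Assumption: the (S,R,R) antipode of the BINOL-derived bis(1-phenylethyl)amine phosphoramidite is taken as the one that delivers (5R)-2 (its mirror image is used if the induction is the opposite). For bicyclic compounds the Why lines use eremophilane numbering (ring carbons C1–C10, acetyl C11/C12) and call the face carrying the C4 and C5 methyl groups β.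

**Route**

Step 1
Reactants: 1 4,4-dimethoxycyclohexa-2,5-dien-1-one
Product: 2 (5R)-4,4-dimethoxy-5-methylcyclohex-2-en-1-one
Conditions: Me2Zn (1.5 equiv), Cu(OTf)2 (2 mol %), phosphoramidite ligand (4 mol %), toluene, −25 °C; aq. NH4Cl; chromatography on Et3N-washed silica
Reagents that add atoms: dimethylzinc, C[Zn]C
Why: Copper-catalysed enantioselective conjugate addition of a dialkylzinc to a quinone monoketal, in which the chiral phosphoramidite–copper methyl species distinguishes the enantiotopic faces of each enone unit of the symmetric dienone and sets the methyl-bearing centre (later C4) as R, while the zinc enolate formed does not add a second time.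

Step 2
Reactants: 2 (5R)-4,4-dimethoxy-5-methylcyclohex-2-en-1-one
Product: 3 (5R,6R)-4,4-dimethoxy-5,6-dimethylcyclohex-2-en-1-one
Conditions: LiN(i-Pr)2 (1.05 equiv), THF, −78 °C; MeI, −78 → −30 °C
Reagents that add atoms: iodomethane, CI
Why: Kinetic α′-enolate methylation at C6, the only enolisable position because C4 is a ketal carbon; the methyl is expected trans to the C5 methyl, but this centre is enolised again in step 3, so its configuration does not matter.

Step 3
Reactants: 3 (5R,6R)-4,4-dimethoxy-5,6-dimethylcyclohex-2-en-1-one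
Product: 4 (5R,6S)-6-[(benzyloxy)methyl]-4,4-dimethoxy-5,6-dimethylcyclohex-2-en-1-one
Conditions: LiN(i-Pr)2 (1.1 equiv), THF, −78 → −20 °C; DMPU, BnOCH2Cl, −78 → −40 °C
Reagents that add atoms: benzyl chloromethyl ether, ClCOCc1ccccc1
Why: Alkylation of the tetrasubstituted lithium enolate, in which the C5 methyl stands pseudoaxial to avoid A(1,2) strain with the enolate C6 methyl and the electrophile enters from the opposite face, placing CH2OBn trans to it and the two methyl groups cis (quaternary centre, later C5, set as S).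

Step 4
Reactants: 4 (5R,6S)-6-[(benzyloxy)methyl]-4,4-dimethoxy-5,6-dimethylcyclohex-2-en-1-one
Product: 5 (2S,3R)-2-[(benzyloxy)methyl]-4,4-dimethoxy-2,3-dimethylcyclohexan-1-one
Conditions: H2 (1 atm), Pd/C, pyridine (0.5 equiv), EtOAc, rt
Reagents that add atoms: none
Why: Catalytic hydrogenation of the disubstituted enone C=C with pyridine as catalyst modifier so that the benzyl ether is kept; the alkene is removed here so that ketal hydrolysis does not give an enedione.

Step 5
Reactants: 5 (2S,3R)-2-[(benzyloxy)methyl]-4,4-dimethoxy-2,3-dimethylcyclohexan-1-one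
Product: 6 (2S,3R)-2-[(benzyloxy)methyl]-2,3-dimethylcyclohexane-1,4-dione
Conditions: PPTS (0.2 equiv), acetone–H2O (10:1), rt
Reagents that add atoms: water, O
Why: Mild acid hydrolysis of the dimethyl ketal, with a weakly acidic buffer chosen to limit epimerisation of the now enolisable methyl-bearing C3.

Step 6
Reactants: 6 (2S,3R)-2-[(benzyloxy)methyl]-2,3-dimethylcyclohexane-1,4-dione
Product: 7 (2S,3R,4S)-2-[(benzyloxy)methyl]-4-hydroxy-2,3-dimethylcyclohexan-1-one
Conditions: LiBH(s-Bu)3 (1.05 equiv), THF, −78 °C; aq. NH4Cl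
Reagents that add atoms: none
Why: Site- and stereoselective reduction by a bulky trialkylborohydride: the C1 ketone next to the quaternary carbon is too hindered at −78 °C, and equatorial hydride delivery to the C4 ketone on the face opposite the adjacent C3 methyl should give the axial alcohol cis to both methyl groups (4S), as in the reduction of 2-methylcyclohexanone to the cis alcohol.

Step 7
Reactants: 7 (2S,3R,4S)-2-[(benzyloxy)methyl]-4-hydroxy-2,3-dimethylcyclohexan-1-one
Product: 8 (1S,2R,3S)-3-[(benzyloxy)methyl]-2,3-dimethyl-4-oxocyclohexyl acetate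
Conditions: Ac2O, pyridine, DMAP (cat.), CH2Cl2, rt
Reagents that add atoms: acetic anhydride, CC(=O)OC(C)=O
Why: DMAP-catalysed acetylation of the secondary alcohol installs the final C3 acetate with retention.

Step 8
Reactants: 8 (1S,2R,3S)-3-[(benzyloxy)methyl]-2,3-dimethyl-4-oxocyclohexyl acetate
Product: 9 (1S,2R,3S)-3-(hydroxymethyl)-2,3-dimethyl-4-oxocyclohexyl acetate
Conditions: H2 (1 atm), Pd(OH)2/C, EtOAc, rt
Reagents that add atoms: none
Why: Hydrogenolysis of the benzyl ether frees the neopentyl primary alcohol, while the ketone and the acetate are inert.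

Step 9
Reactants: 9 (1S,2R,3S)-3-(hydroxymethyl)-2,3-dimethyl-4-oxocyclohexyl acetate
Product: 10 (1S,2R,3S)-3-formyl-2,3-dimethyl-4-oxocyclohexyl acetate
Conditions: Dess–Martin periodinane, pyridine, CH2Cl2, 0 °C → rt; used at once
Reagents that add atoms: none
Why: Dess–Martin oxidation of the primary alcohol under buffered, non-nucleophilic conditions should give the non-enolisable β-keto aldehyde without loss of the formyl group.

Step 10
Reactants: 10 (1S,2R,3S)-3-formyl-2,3-dimethyl-4-oxocyclohexyl acetate; 11 acetylacetone (pentane-2,4-dione)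
Product: 13 (1R,2S,4aS,8aR)-7-acetyl-4a-hydroxy-1,8a-dimethyl-6-oxo-1,2,3,4,4a,5,6,8a-octahydronaphthalen-2-yl acetate, via Knoevenagel alkylidene diketone 12 (not isolated)
Conditions: 11 (1.2 equiv), piperidine (0.2 equiv), AcOH (0.2 equiv), 4 Å MS, CH2Cl2, 0 °C → rt, then 40 °C
Reagents that add atoms: none
Why: Piperidinium acetate condenses the central carbon of 11 with the C6 aldehyde of 10 (Knoevenagel condensation, C6=C7); the neopentyl, non-enolisable aldehyde should react far faster than the C10 ketone flanked by quaternary C5. In alkylidene diketone 12 one acetyl group is necessarily cis to C5, and its methyl group, as enol or piperidine enamine, adds to the C10 ketone (C9–C10) in an intramolecular aldol addition; the closest known reaction type is the amine-mediated Knoevenagel–aldol [3+3] cyclohexenone annulation of a 1,3-diketone with a 1,3-dielectrophile. Ring B closes in the 6-(enolexo)-exo-trig mode. The new C10 carbinol centre is controlled by the C5 quaternary centre: axial attack on the ring A chair by the C6=C7–C8=C9 tether anchored on C5 gives the cis-fused ketol with the 10-hydroxyl cis to the 5-methyl, the usual outcome of six-membered aldol closures onto a ring ketone from the neighbouring carbon, and reversibility of the aldol should let this isomer accumulate. No regiochemical choice arises because the two acetyl groups of 11 are identical, quaternary C5 rules out aromatisation, and the buffered conditions at or below 40 °C are chosen to avoid dehydration of the tertiary ketol and deformylation of 10.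

Step 11
Reactants: 13 (1R,2S,4aS,8aR)-7-acetyl-4a-hydroxy-1,8a-dimethyl-6-oxo-1,2,3,4,4a,5,6,8a-octahydronaphthalen-2-yl acetate
Product: 14 (1R,2S,4aS,8aR)-7-acetyl-1,8a-dimethyl-4a,6-bis[(triethylsilyl)oxy]-1,2,3,4,4a,8a-hexahydronaphthalen-2-yl acetate
Conditions: Et3SiCl (2.5 equiv), NaI (2.5 equiv), Et3N (3 equiv), MeCN, 0 °C → rt
Reagents that add atoms: chlorotriethylsilane, CC[Si](Cl)(CC)CC
Why: Silyl enol ether formation under equilibrating conditions (Et3SiI made in situ, Et3N) silylates the tertiary C10 hydroxyl and should give the more substituted, endocyclic C8=C9 enol ether in preference to the terminal enol ether of the acetyl group, as is usual for R3SiCl/NaI/Et3N enolisation of methylene versus methyl positions.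

Step 12
Reactants: 14 (1R,2S,4aS,8aR)-7-acetyl-1,8a-dimethyl-4a,6-bis[(triethylsilyl)oxy]-1,2,3,4,4a,8a-hexahydronaphthalen-2-yl acetate
Product: 16 (1R,2S,4aR,5S,8aR)-7-acetyl-4a,5-dihydroxy-1,8a-dimethyl-6-oxo-1,2,3,4,4a,5,6,8a-octahydronaphthalen-2-yl acetate, via silyloxy epoxide 15 (not isolated)
Conditions: DMDO (1.1 equiv), acetone–CH2Cl2, −78 → −30 °C; then HF·pyridine, pyridine, THF, 0 °C
Reagents that add atoms: dimethyldioxirane, CC1(C)OO1
Why: Rubottom oxidation, in which DMDO epoxidises the electron-rich C8=C9 enol ether (the electron-poor C6=C7 bond is inert) from the α-face, anti to the 10β-triethylsilyloxy group, so that the C9 oxygen is trans to the C10 oxygen, and buffered HF then opens the silyloxy epoxide to the α-ketol and frees the C10 hydroxyl; the pseudoequatorial 9α-hydroxyl is also expected to be the more stable epimer of this enolisable centre.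

Step 13
Reactants: 16 (1R,2S,4aR,5S,8aR)-7-acetyl-4a,5-dihydroxy-1,8a-dimethyl-6-oxo-1,2,3,4,4a,5,6,8a-octahydronaphthalen-2-yl acetate; 17 angelic acid [(2Z)-2-methylbut-2-enoic acid]
Product: 18 (1S,4aR,5R,6S,8aR)-6-acetoxy-3-acetyl-8a-hydroxy-4a,5-dimethyl-2-oxo-1,2,4a,5,6,7,8,8a-octahydronaphthalen-1-yl (2Z)-2-methylbut-2-enoate (CNP0196241.1)
Conditions: 17 (3 equiv), 2,4,6-trichlorobenzoyl chloride (3 equiv), Et3N (6 equiv), toluene, rt; then 16, 60 °C, no DMAP
Reagents that add atoms: none
Why: Yamaguchi esterification through the mixed 2,4,6-trichlorobenzoic anhydride of angelic acid acylates the secondary C9 hydroxyl and leaves the tertiary C10 hydroxyl, and running it without a nucleophilic catalyst is the established way to keep the Z geometry of the angelate.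

**Compound list**

1 | 4,4-dimethoxycyclohexa-2,5-dien-1-one | COC1(OC)C=CC(=O)C=C1 | starting material
2 | (5R)-4,4-dimethoxy-5-methylcyclohex-2-en-1-one | O=C1C[C@@H](C)C(OC)(OC)C=C1 | intermediate
3 | (5R,6R)-4,4-dimethoxy-5,6-dimethylcyclohex-2-en-1-one (trans) | O=C1[C@H](C)[C@@H](C)C(OC)(OC)C=C1 | intermediate
4 | (5R,6S)-6-[(benzyloxy)methyl]-4,4-dimethoxy-5,6-dimethylcyclohex-2-en-1-one (methyl groups cis) | O=C1[C@](C)(COCc2ccccc2)[C@@H](C)C(OC)(OC)C=C1 | intermediate
5 | (2S,3R)-2-[(benzyloxy)methyl]-4,4-dimethoxy-2,3-dimethylcyclohexan-1-one | O=C1[C@](C)(COCc2ccccc2)[C@@H](C)C(OC)(OC)CC1 | intermediate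
6 | (2S,3R)-2-[(benzyloxy)methyl]-2,3-dimethylcyclohexane-1,4-dione | O=C1[C@](C)(COCc2ccccc2)[C@@H](C)C(=O)CC1 | intermediate
7 | (2S,3R,4S)-2-[(benzyloxy)methyl]-4-hydroxy-2,3-dimethylcyclohexan-1-one (OH cis to both methyl groups) | O=C1[C@](C)(COCc2ccccc2)[C@@H](C)[C@@H](O)CC1 | intermediate
8 | (1S,2R,3S)-3-[(benzyloxy)methyl]-2,3-dimethyl-4-oxocyclohexyl acetate | O=C1[C@](C)(COCc2ccccc2)[C@@H](C)[C@@H](OC(C)=O)CC1 | intermediate
9 | (1S,2R,3S)-3-(hydroxymethyl)-2,3-dimethyl-4-oxocyclohexyl acetate | O=C1[C@](C)(CO)[C@@H](C)[C@@H](OC(C)=O)CC1 | intermediate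
10 | (1S,2R,3S)-3-formyl-2,3-dimethyl-4-oxocyclohexyl acetate | O=C[C@]1(C)[C@@H](C)[C@@H](OC(C)=O)CCC1=O | intermediate
11 | acetylacetone (pentane-2,4-dione) | CC(=O)CC(C)=O | starting material
12 | (1S,2R,3R)-3-(2-acetyl-3-oxobut-1-en-1-yl)-2,3-dimethyl-4-oxocyclohexyl acetate | CC(=O)C(C(C)=O)=C[C@]1(C)[C@@H](C)[C@@H](OC(C)=O)CCC1=O | intermediate
13 | (1R,2S,4aS,8aR)-7-acetyl-4a-hydroxy-1,8a-dimethyl-6-oxo-1,2,3,4,4a,5,6,8a-octahydronaphthalen-2-yl acetate (cis-fused ketol, 10-OH cis to 5-CH3) | CC(=O)C1=C[C@]2(C)[C@@H](C)[C@@H](OC(C)=O)CC[C@]2(O)CC1=O | intermediate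
14 | (1R,2S,4aS,8aR)-7-acetyl-1,8a-dimethyl-4a,6-bis[(triethylsilyl)oxy]-1,2,3,4,4a,8a-hexahydronaphthalen-2-yl acetate (C8=C9 enol ether, 10-O-silyl ether) | CC(=O)C1=C[C@]2(C)[C@@H](C)[C@@H](OC(C)=O)CC[C@]2(O[Si](CC)(CC)CC)C=C1O[Si](CC)(CC)CC | intermediate
15 | 8α,9α-epoxide of 14 (epoxide oxygen on the face opposite the 10β-silyloxy group; 8β-triethylsilyloxy) | CC(=O)C1=C[C@]2(C)[C@@H](C)[C@@H](OC(C)=O)CC[C@]2(O[Si](CC)(CC)CC)[C@@H]3O[C@]13O[Si](CC)(CC)CC | intermediate
16 | (1R,2S,4aR,5S,8aR)-7-acetyl-4a,5-dihydroxy-1,8a-dimethyl-6-oxo-1,2,3,4,4a,5,6,8a-octahydronaphthalen-2-yl acetate (9α-OH trans to 10β-OH) | CC(=O)C1=C[C@]2(C)[C@@H](C)[C@@H](OC(C)=O)CC[C@]2(O)[C@H](O)C1=O | intermediate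
17 | angelic acid, (2Z)-2-methylbut-2-enoic acid | C/C=C(/C)C(=O)O | starting material
18 | (1S,4aR,5R,6S,8aR)-6-acetoxy-3-acetyl-8a-hydroxy-4a,5-dimethyl-2-oxo-1,2,4a,5,6,7,8,8a-octahydronaphthalen-1-yl (2Z)-2-methylbut-2-enoate | C/C=C(/C)C(=O)O[C@@H]1C(=O)C(C(C)=O)=C[C@]2(C)[C@@H](C)[C@@H](OC(C)=O)CC[C@]12O | target

**Totals**

Total step count: 13. Longest linear sequence: 13 steps (1 → 18).

**Steps most likely to fail**

Step 10 (key step). The amine may attack the β-keto aldehyde and split off the formyl group before condensation, and ring closure onto the hindered C10 ketone may be slow or be followed by dehydration of the ketol. The fallback sets out from 10 and 11 and separates the two events without any amine. A TiCl4/pyridine Knoevenagel condensation (THF, 0 °C) gives alkylidene diketone 12, which is now isolated. LiN(SiMe3)2 (1.05 equiv, THF, −78 °C) then deprotonates the conjugated acetyl methyl, and the lithium enolate of the cis acetyl closes onto C10. A cold quench with AcOH returns the route at ketol 13. This detour makes no compound outside the list (F0).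

Step 11. Enolisation may take place at the wrong site, silylating the acetyl methyl (C12) or both positions instead of C9, or the tertiary silyl ether may ionise and eliminate. The fallback sets out from 13 and blocks the acetyl group first.
- Et3SiOTf/2,6-lutidine (CH2Cl2, −78 °C) gives the 10-O-triethylsilyl ether of 13 F1.
- Kinetic deprotonation with LiN(i-Pr)2 (THF, −78 °C) goes to the unhindered acetyl methyl, and trapping with t-BuMe2SiCl/DMPU gives the acetyl tert-butyldimethylsilyl enol ether F2.
- C9 is now the only enolisable position. KN(SiMe3)2 (THF, −78 °C) followed by 2-(phenylsulfonyl)-3-phenyloxaziridine hydroxylates it anti to the 10β-silyloxy group to give the 9α-hydroxy ketone F3.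
- HF·pyridine (THF, 0 °C) removes both silyl groups and returns the route at diol 16.

Step 12. Facial selectivity of the epoxidation may be poor: attack on the β-face, syn to the C10 oxygen, would give the 9β-hydroxy epimer. The fallback sets out from 14 and makes the C9–O bond by inversion, so that β-face attack becomes the wanted event.
- NBS (THF, −78 °C) brominates C9 of the enol ether to give the 9β-bromo 10-O-triethylsilyl ketone F4.
- HF·pyridine frees the tertiary hydroxyl to give the 9β-bromo ketol F5.
- Caesium angelate (preformed from 17 and Cs2CO3; DMF, rt → 40 °C) displaces the bromide with inversion and returns the route directly at target 18. C9 has no neighbour carrying a β-hydrogen (C10 is quaternary, C8 a carbonyl), so elimination cannot compete, and carboxylate alkylation keeps the Z geometry of the angelate.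

**Further compounds**

F0 | step 10 | none | none
F1 | step 11 | 10-O-triethylsilyl ether of ketol 13 | CC(=O)C1=C[C@]2(C)[C@@H](C)[C@@H](OC(C)=O)CC[C@]2(O[Si](CC)(CC)CC)CC1=O
F2 | step 11 | F1 with the acetyl group as its tert-butyldimethylsilyl enol ether (C11=C12) | C=C(O[Si](C)(C)C(C)(C)C)C1=C[C@]2(C)[C@@H](C)[C@@H](OC(C)=O)CC[C@]2(O[Si](CC)(CC)CC)CC1=O
F3 | step 11 | 9α-hydroxy derivative of F2 | C=C(O[Si](C)(C)C(C)(C)C)C1=C[C@]2(C)[C@@H](C)[C@@H](OC(C)=O)CC[C@]2(O[Si](CC)(CC)CC)[C@H](O)C1=O
F4 | step 12 | 9β-bromo-10β-(triethylsilyloxy) ketone (bromine cis to the C10 oxygen) | CC(=O)C1=C[C@]2(C)[C@@H](C)[C@@H](OC(C)=O)CC[C@]2(O[Si](CC)(CC)CC)[C@@H](Br)C1=O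
F5 | step 12 | 9β-bromo-10β-hydroxy ketone | CC(=O)C1=C[C@]2(C)[C@@H](C)[C@@H](OC(C)=O)CC[C@]2(O)[C@@H](Br)C1=O
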